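**Plan** (carotenoid numbering: ring C1–C6 with C1 = CMe2, C3 = CHOH, C5 = O-bearing quaternary carbon, C6 = ring alkene carbon; C7 = ring CH=, C8 = O–CH, chain C9…C15, C15'…C8' = CHO)
- Retrosynthesis: the polyene is cut at C9'=C10' (formyl ylide), C11'=C12' (cyanomethylphosphonate) and C11=C12 (Wittig on 2,7-dimethyloctatrienedial), leaving a C15 hexahydrobenzofuran enoate. That is cut in one stroke at C7–C8 and O–C5 into a C5 oxo-enoate and a C10 cyclohexenylmethyl sulfonium salt.
- Forward: the cyclohexene ring comes from actinol and is homologated at C6. Step 9 annulates the dihydrofuran ring onto it as a formal (3+2) reaction of the aldehyde C=O with the C5–C6–C7 unit. The chain then grows C15 → C27 → C30.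
- Enabling feature: C7 is an exocyclic carbon on the fully substituted C5=C6 alkene of the cyclohexene ring, so an oxirane across C7–C8 is a latent allyl cation whose tertiary end C5 lies five atoms from the oxygen on C8. The enoate on C8 keeps the C8–O bond from ionising.
- Stereochemistry: C3 from (4R,6R)-actinol by Mitsunobu inversion; C8 from the chiral sulfide of the ylide; C5 from C3 through a chair-like closure (oxygen cis to the C3 oxygen, also the more stable epimer).

Key step: step 9

Assumption: (4R,6R)-actinol, both antipodes of isothiocineole, ethyl (2E)-3-methyl-4-oxobut-2-enoate and 2,7-dimethylocta-2,4,6-trienedial are taken as purchasable, and the (1S,4S,5S) sulfide is taken to be the antipode whose allylic ylides give (S,S)-trans-oxiranes (its mirror image would replace it, with no other change, if the facial model demands).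

**Step 1**
Reactants: 1 (4R,6R)-4-hydroxy-2,2,6-trimethylcyclohexan-1-one
Product: 2 (4S,6R)-4-(4-nitrobenzoyloxy)-2,2,6-trimethylcyclohexan-1-one
Conditions: 4-O2NC6H4CO2H, PPh3, diisopropyl azodicarboxylate, THF, 0 °C to rt
Reagents that add atoms: 4-nitrobenzoic acid, OC(=O)c1ccc(cc1)[N+](=O)[O-]
Why: Mitsunobu reaction, in which the carboxylate displaces the alkoxyphosphonium ion of the unhindered secondary alcohol by SN2 and so inverts C4 from R to S (the configuration needed at C3 of the target) while the ketone is untouched.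

**Step 2**
Reactants: 2 (4S,6R)-4-(4-nitrobenzoyloxy)-2,2,6-trimethylcyclohexan-1-one
Product: 3 (4S,6R)-4-hydroxy-2,2,6-trimethylcyclohexan-1-one
Conditions: K2CO3 (0.2 equiv), MeOH, rt
Reagents that add atoms: none
Why: base-catalysed transesterification (methanolysis) frees the inverted alcohol, and any epimerisation of the C6 centre next to the ketone is without consequence because that carbon becomes sp2 in step 4.

**Step 3**
Reactants: 3 (4S,6R)-4-hydroxy-2,2,6-trimethylcyclohexan-1-one
Product: 4 (4S,6R)-4-(tert-butyldimethylsilyloxy)-2,2,6-trimethylcyclohexan-1-one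
Conditions: t-BuMe2SiCl, imidazole, DMF, rt
Reagents that add atoms: tert-butyldimethylsilyl chloride, CC(C)(C)[Si](C)(C)Cl
Why: imidazole-promoted silylation of the secondary alcohol gives an ether that survives the base, hydride, ylide and Lewis-acid steps that follow and fixes the equatorial preference used in step 9.

**Step 4**
Reactants: 4 (4S,6R)-4-(tert-butyldimethylsilyloxy)-2,2,6-trimethylcyclohexan-1-one
Product: 6 (4S)-4-(tert-butyldimethylsilyloxy)-2,6,6-trimethylcyclohex-1-en-1-yl trifluoromethanesulfonate, via potassium enolate 5 (not isolated)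
Conditions: KN(SiMe3)2, THF, −78 °C; then PhN(SO2CF3)2, −78 °C to rt
Reagents that add atoms: N-phenylbis(trifluoromethanesulfonimide), O=S(=O)(N(c1ccccc1)S(=O)(=O)C(F)(F)F)C(F)(F)F
Why: enol triflate formation, in which the ketone has a single enolisable position (C6–H) so that only the tetrasubstituted enolate can form and be O-sulfonylated; the C6 stereocentre is removed here.

**Step 5**
Reactants: 6 (4S)-4-(tert-butyldimethylsilyloxy)-2,6,6-trimethylcyclohex-1-en-1-yl trifluoromethanesulfonate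
Product: 7 methyl (4S)-4-(tert-butyldimethylsilyloxy)-2,6,6-trimethylcyclohex-1-ene-1-carboxylate
Conditions: CO (1 atm), MeOH, Et3N, Pd(OAc)2 (5 mol %), Ph2P(CH2)3PPh2, DMF, 70 °C
Reagents that add atoms: carbon monoxide, [C-]#[O+]; methanol, CO
Why: palladium-catalysed alkoxycarbonylation of an enol triflate (oxidative addition to zerovalent palladium, CO insertion, methanolysis) installs C7 at the ester level on the hindered ring carbon, where the small CO ligand is tolerated.

**Step 6**
Reactants: 7 methyl (4S)-4-(tert-butyldimethylsilyloxy)-2,6,6-trimethylcyclohex-1-ene-1-carboxylate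
Product: 8 [(4S)-4-(tert-butyldimethylsilyloxy)-2,6,6-trimethylcyclohex-1-en-1-yl]methanol
Conditions: i-Bu2AlH (2.5 equiv), CH2Cl2, −78 to 0 °C; aqueous potassium sodium tartrate
Reagents that add atoms: none
Why: hydride reduction of the conjugated ester to the primary allylic alcohol (two 1,2-additions of i-Bu2AlH) touches no stereocentre and leaves the silyl ether intact.

**Step 7**
Reactants: 8 [(4S)-4-(tert-butyldimethylsilyloxy)-2,6,6-trimethylcyclohex-1-en-1-yl]methanol
Product: 9 (4S)-1-(bromomethyl)-4-(tert-butyldimethylsilyloxy)-2,6,6-trimethylcyclohex-1-ene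
Conditions: CBr4, PPh3, CH2Cl2, 0 °C
Reagents that add atoms: tetrabromomethane, BrC(Br)(Br)Br
Why: Appel reaction under neutral conditions converts the primary allylic alcohol into the bromide by SN2 displacement without disturbing the silyl ether.

**Step 8**
Reactants: 9 (4S)-1-(bromomethyl)-4-(tert-butyldimethylsilyloxy)-2,6,6-trimethylcyclohex-1-ene; 10 (1S,4S,5S)-4,7,7-trimethyl-6-thiabicyclo[3.2.1]octane (isothiocineole)
Product: 11 S-{[(4S)-4-(tert-butyldimethylsilyloxy)-2,6,6-trimethylcyclohex-1-en-1-yl]methyl}-(1S,4S,5S)-isothiocineolium trifluoromethanesulfonate (one configuration at sulfur, from alkylation on the less hindered lone pair)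
Conditions: LiOSO2CF3, CH2Cl2/H2O, rt
Reagents that add atoms: lithium trifluoromethanesulfonate, [Li+].[O-]S(=O)(=O)C(F)(F)F
Why: S-alkylation of the sulfide by the primary allylic bromide (SN2), driven by exchange of bromide for non-nucleophilic triflate, should give one sulfonium diastereomer whose only acidic position is C7.

**Step 9**
Reactants: 11 S-{[(4S)-4-(tert-butyldimethylsilyloxy)-2,6,6-trimethylcyclohex-1-en-1-yl]methyl}-(1S,4S,5S)-isothiocineolium trifluoromethanesulfonate; 12 ethyl (2E)-3-methyl-4-oxobut-2-enoate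
Product: 15 ethyl (2E)-3-[(2R,6R,7aR)-6-(tert-butyldimethylsilyloxy)-4,4,7a-trimethyl-2,4,5,6,7,7a-hexahydro-1-benzofuran-2-yl]but-2-enoate, via sulfonium ylide 13 (not isolated), via trans vinyl oxirane 14 (not isolated)
Conditions: KN(SiMe3)2, toluene/THF, −78 °C; then 12, −78 to 0 °C; then Cu(CF3COCHCOCF3)2 (copper bis(hexafluoroacetylacetonate), 5 mol %), 0 to 40 °C, same flask
Reagents that add atoms: none
Why: Proposed new method: deprotonation of 11 gives the allylic sulfonium ylide 13, whose C7 adds to the aldehyde of 12 and closes (3-exo-tet, loss of sulfide 10) to the trans vinyl oxirane 14; the copper catalyst should then ionise only the C7–O bond, because that cation is an allyl cation ending at the fully substituted C5 whereas a cation at C8 would sit next to the electron-poor enoate, and the oxygen on C8 closes on C5 (5-endo-trig collapse of the alkoxide onto the twisted allyl cation, a formal 1,3-shift of oxygen), so that the C7–C8 and O–C5 bonds arise in one flask as a formal (3+2) annulation of a C=O with the C5–C6–C7 unit. The closest known reactions are the sulfur-ylide (Corey–Chaykovsky-type) synthesis of vinyl oxiranes from allylic sulfonium salts and aldehydes and the copper bis(hexafluoroacetylacetonate)-catalysed ring expansion of vinyl oxiranes to 2,5-dihydrofurans; their merger in one operation and the formation of a quaternary C–O centre are the untested parts. C8 is set by the chiral sulfide, which fixes the face of the ylide carbon, together with the anti (trans) course of betaine formation, and it is kept in the second stage because the C8–O bond is never broken, while the C7 centre is erased and serves only as a relay. C5 is set by the ring: closure passes through the chair in which the C5 methyl is axial, the new C5–O bond lies in the plane of the C6=C7 bond and the C3 silyloxy group is equatorial, which places the new oxygen cis to the C3 oxygen, and since this is also the more stable epimer any reversibility of the ionisation feeds the same isomer. The step needs 1,2- over 1,4-addition of the ylide to the oxo-enoate (the aldehyde carbonyl is the most electrophilic site and the alkene is trisubstituted) and ring closure in preference to a 1,2-hydride shift to a ketone (favoured by the copper catalyst and the five-membered geometry).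

**Step 10**
Reactants: 15 ethyl (2E)-3-[(2R,6R,7aR)-6-(tert-butyldimethylsilyloxy)-4,4,7a-trimethyl-2,4,5,6,7,7a-hexahydro-1-benzofuran-2-yl]but-2-enoate
Product: 16 (2E)-3-[(2R,6R,7aR)-6-(tert-butyldimethylsilyloxy)-4,4,7a-trimethyl-2,4,5,6,7,7a-hexahydro-1-benzofuran-2-yl]but-2-en-1-ol
Conditions: i-Bu2AlH (2.2 equiv), CH2Cl2, −78 °C; aqueous potassium sodium tartrate
Reagents that add atoms: none
Why: i-Bu2AlH reduces the enoate to the allylic alcohol at low temperature (1,2-reduction) and leaves the allylic ether, the silyl ether and all stereocentres intact.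

**Step 11**
Reactants: 16 (2E)-3-[(2R,6R,7aR)-6-(tert-butyldimethylsilyloxy)-4,4,7a-trimethyl-2,4,5,6,7,7a-hexahydro-1-benzofuran-2-yl]but-2-en-1-ol
Product: 18 {(2E)-3-[(2R,6R,7aR)-6-(tert-butyldimethylsilyloxy)-4,4,7a-trimethyl-2,4,5,6,7,7a-hexahydro-1-benzofuran-2-yl]but-2-en-1-yl}triphenylphosphonium bromide, via allylic bromide 17 (not isolated)
Conditions: CBr4 (1.1 equiv), PPh3 (2.3 equiv), CH2Cl2, 0 °C to rt
Reagents that add atoms: triphenylphosphine, c1ccc(cc1)P(c1ccccc1)c1ccccc1; tetrabromomethane, BrC(Br)(Br)Br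
Why: Appel bromination followed in the same flask by SN2 quaternisation of PPh3 gives the allylic phosphonium salt without acid, so the acid-labile C8–O bond is not ionised.

**Step 12**
Reactants: 19 (2E,4E,6E)-2,7-dimethylocta-2,4,6-trienedial (3 equiv); 20 diethyl (cyanomethyl)phosphonate
Product: 22 (2E,4E,6E,8E)-4,9-dimethyl-10-oxodeca-2,4,6,8-tetraenenitrile, via sodium phosphonate carbanion 21 (not isolated)
Conditions: NaH, THF, 0 °C; then 19, 0 °C to rt; then I2 (1 mol %), CH2Cl2, rt, daylight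
Reagents that add atoms: none
Why: Horner–Wadsworth–Emmons reaction of the stabilised phosphonate carbanion with one formyl group of the dialdehyde used in excess (statistical mono-olefination) should give mainly the E alkene, and iodine-catalysed equilibration completes the all-E geometry.

**Step 13**
Reactants: 18 {(2E)-3-[(2R,6R,7aR)-6-(tert-butyldimethylsilyloxy)-4,4,7a-trimethyl-2,4,5,6,7,7a-hexahydro-1-benzofuran-2-yl]but-2-en-1-yl}triphenylphosphonium bromide; 22 (2E,4E,6E,8E)-4,9-dimethyl-10-oxodeca-2,4,6,8-tetraenenitrile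
Product: 24 (2E,4E,6E,8E,10E,12E)-13-[(2R,6R,7aR)-6-(tert-butyldimethylsilyloxy)-4,4,7a-trimethyl-2,4,5,6,7,7a-hexahydro-1-benzofuran-2-yl]-4,9-dimethyltetradeca-2,4,6,8,10,12-hexaenenitrile, via phosphonium ylide 23 (not isolated)
Conditions: NaOMe, MeOH/CH2Cl2, 0 °C to rt; then heptane, 90 °C, dark
Reagents that add atoms: none
Why: Wittig reaction of the semi-stabilised allylic ylide with the α-methyl enal forms C11=C12, the Z/E mixture usual for this ylide class is equilibrated thermally to the all-E polyene, and the nitrile is inert to the ylide.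

**Step 14**
Reactants: 24 (2E,4E,6E,8E,10E,12E)-13-[(2R,6R,7aR)-6-(tert-butyldimethylsilyloxy)-4,4,7a-trimethyl-2,4,5,6,7,7a-hexahydro-1-benzofuran-2-yl]-4,9-dimethyltetradeca-2,4,6,8,10,12-hexaenenitrile
Product: 25 (2E,4E,6E,8E,10E,12E)-13-[(2R,6R,7aR)-6-(tert-butyldimethylsilyloxy)-4,4,7a-trimethyl-2,4,5,6,7,7a-hexahydro-1-benzofuran-2-yl]-4,9-dimethyltetradeca-2,4,6,8,10,12-hexaenal
Conditions: i-Bu2AlH (1.2 equiv), toluene, −78 °C; then aqueous potassium sodium tartrate, 0 °C
Reagents that add atoms: water, O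
Why: nitrile-to-aldehyde reduction, in which i-Bu2AlH adds once to the conjugated nitrile (1,2-selective on polyene nitriles) and neutral aqueous work-up releases the enal without acid that would epimerise C8.

**Step 15**
Reactants: 25 (2E,4E,6E,8E,10E,12E)-13-[(2R,6R,7aR)-6-(tert-butyldimethylsilyloxy)-4,4,7a-trimethyl-2,4,5,6,7,7a-hexahydro-1-benzofuran-2-yl]-4,9-dimethyltetradeca-2,4,6,8,10,12-hexaenal; 26 2-(triphenyl-λ5-phosphanylidene)propanal
Product: 27 (2E,4E,6E,8E,10E,12E,14E)-15-[(2R,6R,7aR)-6-(tert-butyldimethylsilyloxy)-4,4,7a-trimethyl-2,4,5,6,7,7a-hexahydro-1-benzofuran-2-yl]-2,6,11-trimethylhexadeca-2,4,6,8,10,12,14-heptaenal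
Conditions: toluene, 80 °C, dark
Reagents that add atoms: none
Why: Wittig reaction of the stabilised formyl ylide with the unhindered enal should give the E-configured α-methyl enal terminus directly, and the α-branched, less electrophilic product aldehyde should not react further.

**Step 16**
Reactants: 27 (2E,4E,6E,8E,10E,12E,14E)-15-[(2R,6R,7aR)-6-(tert-butyldimethylsilyloxy)-4,4,7a-trimethyl-2,4,5,6,7,7a-hexahydro-1-benzofuran-2-yl]-2,6,11-trimethylhexadeca-2,4,6,8,10,12,14-heptaenal
Product: 28 (2E,4E,6E,8E,10E,12E,14E)-15-[(2R,6R,7aR)-6-hydroxy-4,4,7a-trimethyl-2,4,5,6,7,7a-hexahydro-1-benzofuran-2-yl]-2,6,11-trimethylhexadeca-2,4,6,8,10,12,14-heptaenal (the target, (3R,5R,8R)-5,8-epoxy-3-hydroxy-5,8-dihydro-8'-apo-β-caroten-8'-al)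
Conditions: Bu4NF, AcOH, THF, 0 °C to rt
Reagents that add atoms: none
Why: fluoride-mediated desilylation buffered with acetic acid removes the silyl ether without strong acid that would epimerise C8 or free base that would condense the polyenal.

**Compound list**
1 | (4R,6R)-4-hydroxy-2,2,6-trimethylcyclohexan-1-one ((4R,6R)-actinol) | O=C1C(C)(C)C[C@H](O)C[C@H]1C | starting material
2 | (4S,6R)-4-(4-nitrobenzoyloxy)-2,2,6-trimethylcyclohexan-1-one | O=C1C(C)(C)C[C@@H](OC(=O)c2ccc(cc2)[N+](=O)[O-])C[C@H]1C | intermediate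
3 | (4S,6R)-4-hydroxy-2,2,6-trimethylcyclohexan-1-one | O=C1C(C)(C)C[C@@H](O)C[C@H]1C | intermediate
4 | (4S,6R)-4-(tert-butyldimethylsilyloxy)-2,2,6-trimethylcyclohexan-1-one | O=C1C(C)(C)C[C@@H](O[Si](C)(C)C(C)(C)C)C[C@H]1C | intermediate
5 | potassium enolate of 4 | CC1=C([O-])C(C)(C)C[C@@H](O[Si](C)(C)C(C)(C)C)C1.[K+] | intermediate
6 | (4S)-4-(tert-butyldimethylsilyloxy)-2,6,6-trimethylcyclohex-1-en-1-yl trifluoromethanesulfonate | CC1=C(OS(=O)(=O)C(F)(F)F)C(C)(C)C[C@@H](O[Si](C)(C)C(C)(C)C)C1 | intermediate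
7 | methyl (4S)-4-(tert-butyldimethylsilyloxy)-2,6,6-trimethylcyclohex-1-ene-1-carboxylate | CC1=C(C(=O)OC)C(C)(C)C[C@@H](O[Si](C)(C)C(C)(C)C)C1 | intermediate
8 | [(4S)-4-(tert-butyldimethylsilyloxy)-2,6,6-trimethylcyclohex-1-en-1-yl]methanol | CC1=C(CO)C(C)(C)C[C@@H](O[Si](C)(C)C(C)(C)C)C1 | intermediate
9 | (4S)-1-(bromomethyl)-4-(tert-butyldimethylsilyloxy)-2,6,6-trimethylcyclohex-1-ene | CC1=C(CBr)C(C)(C)C[C@@H](O[Si](C)(C)C(C)(C)C)C1 | intermediate
10 | (1S,4S,5S)-4,7,7-trimethyl-6-thiabicyclo[3.2.1]octane (isothiocineole) | C[C@H]1CC[C@H]2C[C@@H]1SC2(C)C | starting material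
11 | S-{[(4S)-4-(tert-butyldimethylsilyloxy)-2,6,6-trimethylcyclohex-1-en-1-yl]methyl}-(1S,4S,5S)-isothiocineolium trifluoromethanesulfonate | CC1=C(C[S+]2[C@H]3C[C@H](CC[C@@H]3C)C2(C)C)C(C)(C)C[C@@H](O[Si](C)(C)C(C)(C)C)C1.[O-]S(=O)(=O)C(F)(F)F | intermediate
12 | ethyl (2E)-3-methyl-4-oxobut-2-enoate | CCOC(=O)/C=C(\C)C=O | starting material
13 | sulfonium ylide of 11 (carbanion at C7) | CC1=C([CH-][S+]2[C@H]3C[C@H](CC[C@@H]3C)C2(C)C)C(C)(C)C[C@@H](O[Si](C)(C)C(C)(C)C)C1 | intermediate
14 | ethyl (2E)-3-[(2S,3S)-3-{(4S)-4-(tert-butyldimethylsilyloxy)-2,6,6-trimethylcyclohex-1-en-1-yl}oxiran-2-yl]but-2-enoate | CCOC(=O)/C=C(\C)[C@@H]1O[C@H]1C2=C(C)C[C@H](O[Si](C)(C)C(C)(C)C)CC2(C)C | intermediate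
15 | ethyl (2E)-3-[(2R,6R,7aR)-6-(tert-butyldimethylsilyloxy)-4,4,7a-trimethyl-2,4,5,6,7,7a-hexahydro-1-benzofuran-2-yl]but-2-enoate | CCOC(=O)/C=C(\C)[C@H]1C=C2C(C)(C)C[C@@H](O[Si](C)(C)C(C)(C)C)C[C@@]2(C)O1 | intermediate
16 | (2E)-3-[(2R,6R,7aR)-6-(tert-butyldimethylsilyloxy)-4,4,7a-trimethyl-2,4,5,6,7,7a-hexahydro-1-benzofuran-2-yl]but-2-en-1-ol | OC/C=C(\C)[C@H]1C=C2C(C)(C)C[C@@H](O[Si](C)(C)C(C)(C)C)C[C@@]2(C)O1 | intermediate
17 | (2R,6R,7aR)-2-[(2E)-4-bromobut-2-en-2-yl]-6-(tert-butyldimethylsilyloxy)-4,4,7a-trimethyl-2,4,5,6,7,7a-hexahydro-1-benzofuran | BrC/C=C(\C)[C@H]1C=C2C(C)(C)C[C@@H](O[Si](C)(C)C(C)(C)C)C[C@@]2(C)O1 | intermediate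
18 | {(2E)-3-[(2R,6R,7aR)-6-(tert-butyldimethylsilyloxy)-4,4,7a-trimethyl-2,4,5,6,7,7a-hexahydro-1-benzofuran-2-yl]but-2-en-1-yl}triphenylphosphonium bromide | c1ccccc1[P+](c1ccccc1)(c1ccccc1)C/C=C(\C)[C@H]1C=C2C(C)(C)C[C@@H](O[Si](C)(C)C(C)(C)C)C[C@@]2(C)O1.[Br-] | intermediate
19 | (2E,4E,6E)-2,7-dimethylocta-2,4,6-trienedial | O=C/C(C)=C/C=C/C=C(\C)C=O | starting material
20 | diethyl (cyanomethyl)phosphonate | CCOP(=O)(CC#N)OCC | starting material
21 | sodium salt of the carbanion of 20 | [Na+].CCOP(=O)([CH-]C#N)OCC | intermediate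
22 | (2E,4E,6E,8E)-4,9-dimethyl-10-oxodeca-2,4,6,8-tetraenenitrile | N#C/C=C/C(C)=C/C=C/C=C(\C)C=O | intermediate
23 | phosphonium ylide of 18 | c1ccccc1P(c1ccccc1)(c1ccccc1)=C/C=C(\C)[C@H]1C=C2C(C)(C)C[C@@H](O[Si](C)(C)C(C)(C)C)C[C@@]2(C)O1 | intermediate
24 | (2E,4E,6E,8E,10E,12E)-13-[(2R,6R,7aR)-6-(tert-butyldimethylsilyloxy)-4,4,7a-trimethyl-2,4,5,6,7,7a-hexahydro-1-benzofuran-2-yl]-4,9-dimethyltetradeca-2,4,6,8,10,12-hexaenenitrile | N#C/C=C/C(C)=C/C=C/C=C(C)/C=C/C=C(\C)[C@H]1C=C2C(C)(C)C[C@@H](O[Si](C)(C)C(C)(C)C)C[C@@]2(C)O1 | intermediate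
25 | (2E,4E,6E,8E,10E,12E)-13-[(2R,6R,7aR)-6-(tert-butyldimethylsilyloxy)-4,4,7a-trimethyl-2,4,5,6,7,7a-hexahydro-1-benzofuran-2-yl]-4,9-dimethyltetradeca-2,4,6,8,10,12-hexaenal | O=C/C=C/C(C)=C/C=C/C=C(C)/C=C/C=C(\C)[C@H]1C=C2C(C)(C)C[C@@H](O[Si](C)(C)C(C)(C)C)C[C@@]2(C)O1 | intermediate
26 | 2-(triphenyl-λ5-phosphanylidene)propanal | CC(C=O)=P(c1ccccc1)(c1ccccc1)c1ccccc1 | starting material
27 | (2E,4E,6E,8E,10E,12E,14E)-15-[(2R,6R,7aR)-6-(tert-butyldimethylsilyloxy)-4,4,7a-trimethyl-2,4,5,6,7,7a-hexahydro-1-benzofuran-2-yl]-2,6,11-trimethylhexadeca-2,4,6,8,10,12,14-heptaenal | C\C(C=O)=C/C=C/C(C)=C/C=C/C=C(C)/C=C/C=C(\C)[C@H]1C=C2C(C)(C)C[C@@H](O[Si](C)(C)C(C)(C)C)C[C@@]2(C)O1 | intermediate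
28 | (2E,4E,6E,8E,10E,12E,14E)-15-[(2R,6R,7aR)-6-hydroxy-4,4,7a-trimethyl-2,4,5,6,7,7a-hexahydro-1-benzofuran-2-yl]-2,6,11-trimethylhexadeca-2,4,6,8,10,12,14-heptaenal | C\C(C=O)=C/C=C/C(C)=C/C=C/C=C(C)/C=C/C=C(\C)[C@H]1C=C2C(C)(C)C[C@@H](O)C[C@@]2(C)O1 | target

**Total step count:** 16. **Longest linear sequence:** 15 (steps 1 to 11 and 13 to 16).

**Steps most likely to fail**

Step 9 (proposed new method). The ylide may add in the conjugate sense to the oxo-enoate (cyclopropanation) in place of 1,2-addition. The oxirane may open with a hydride shift or proton loss in place of ring closure, or the liberated sulfide may slow the copper catalyst. Incomplete trans selectivity would erode the configuration at C8, and the closure on C5 may show poor facial selectivity. Fallback by known chemistry, setting out from 9: heating 9 with PPh3 should give {[(4S)-4-(tert-butyldimethylsilyloxy)-2,6,6-trimethylcyclohex-1-en-1-yl]methyl}triphenylphosphonium bromide F1. Wittig reaction of its ylide (NaOMe, MeOH) with aldehyde 12 gives ethyl (2E,4E)-5-[(4S)-4-(tert-butyldimethylsilyloxy)-2,6,6-trimethylcyclohex-1-en-1-yl]-3-methylpenta-2,4-dienoate F2, which carries the C7=C8 alkene of the ordinary carotenoid end group. 3-Chloroperbenzoic acid epoxidises the electron-rich ring alkene, and the syn 5,6-epoxide F3 ((3R,5R,6S) in carotenoid numbering) is separated from its anti isomer. Trace HCl in CHCl3 then triggers the known epoxide-to-furanoid rearrangement (here the O–C8 bond is the one formed), giving 15 together with its C8 epimer, which is removed by chromatography. The route resumes at 15.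

Step 13. The allylic ylide carries the C8–O bond in a vinylogous β-position, so reversible ring opening of the dihydrofuran could scramble C8, and the Z/E mixture at C11=C12 may not equilibrate cleanly. Fallback with the polarity inverted, setting out from 16 and 22: MnO2 oxidises 16 to (2E)-3-[(2R,6R,7aR)-6-(tert-butyldimethylsilyloxy)-4,4,7a-trimethyl-2,4,5,6,7,7a-hexahydro-1-benzofuran-2-yl]but-2-enal F4. NaBH4/CeCl3 reduces 22 to (2E,4E,6E,8E)-10-hydroxy-4,9-dimethyldeca-2,4,6,8-tetraenenitrile F5, PBr3 gives the bromide F6, and Arbuzov reaction with P(OEt)3 gives diethyl [(2E,4E,6E,8E)-9-cyano-2,7-dimethylnona-2,4,6,8-tetraen-1-yl]phosphonate F7. Horner–Wadsworth–Emmons reaction of F7 (NaH, THF) with F4 places the carbanion on the polyene partner, far from C8, and comes back to the route at 24.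

Step 5. Oxidative addition and CO insertion at the tetrasubstituted triflate, flanked by a gem-dimethyl and a methyl group, may be so slow that hydrolysis or reduction of the triflate takes over. Fallback, setting out from 4: condensation with 2,4,6-triisopropylbenzenesulfonohydrazide gives the hydrazone F8. Shapiro reaction (n-BuLi, THF, −78 to 0 °C) gives [(4S)-4-(tert-butyldimethylsilyloxy)-2,6,6-trimethylcyclohex-1-en-1-yl]lithium F9, which is trapped with paraformaldehyde to come back to the route at 8, so that steps 4 to 6 are bypassed.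

**Further compounds**
F1 | step 9 | {[(4S)-4-(tert-butyldimethylsilyloxy)-2,6,6-trimethylcyclohex-1-en-1-yl]methyl}triphenylphosphonium bromide | CC1=C(C[P+](c2ccccc2)(c2ccccc2)c2ccccc2)C(C)(C)C[C@@H](O[Si](C)(C)C(C)(C)C)C1.[Br-]
F2 | step 9 | ethyl (2E,4E)-5-[(4S)-4-(tert-butyldimethylsilyloxy)-2,6,6-trimethylcyclohex-1-en-1-yl]-3-methylpenta-2,4-dienoate | CCOC(=O)/C=C(C)/C=C/C1=C(C)C[C@H](O[Si](C)(C)C(C)(C)C)CC1(C)C
F3 | step 9 | ethyl (2E,4E)-5-[(1S,4R,6R)-4-(tert-butyldimethylsilyloxy)-2,2,6-trimethyl-7-oxabicyclo[4.1.0]heptan-1-yl]-3-methylpenta-2,4-dienoate (syn 5,6-epoxide) | CCOC(=O)/C=C(C)/C=C/[C@@]12O[C@]1(C)C[C@H](O[Si](C)(C)C(C)(C)C)CC2(C)C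
F4 | step 13 | (2E)-3-[(2R,6R,7aR)-6-(tert-butyldimethylsilyloxy)-4,4,7a-trimethyl-2,4,5,6,7,7a-hexahydro-1-benzofuran-2-yl]but-2-enal | O=C/C=C(\C)[C@H]1C=C2C(C)(C)C[C@@H](O[Si](C)(C)C(C)(C)C)C[C@@]2(C)O1
F5 | step 13 | (2E,4E,6E,8E)-10-hydroxy-4,9-dimethyldeca-2,4,6,8-tetraenenitrile | N#C/C=C/C(C)=C/C=C/C=C(\C)CO
F6 | step 13 | (2E,4E,6E,8E)-10-bromo-4,9-dimethyldeca-2,4,6,8-tetraenenitrile | N#C/C=C/C(C)=C/C=C/C=C(\C)CBr
F7 | step 13 | diethyl [(2E,4E,6E,8E)-9-cyano-2,7-dimethylnona-2,4,6,8-tetraen-1-yl]phosphonate | N#C/C=C/C(C)=C/C=C/C=C(\C)CP(=O)(OCC)OCC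
F8 | step 5 | 2,4,6-triisopropylbenzenesulfonohydrazone of 4 | CC(C)c1cc(C(C)C)c(c(c1)C(C)C)S(=O)(=O)NN=C1C(C)(C)C[C@@H](O[Si](C)(C)C(C)(C)C)C[C@H]1C
F9 | step 5 | [(4S)-4-(tert-butyldimethylsilyloxy)-2,6,6-trimethylcyclohex-1-en-1-yl]lithium | [Li]C1=C(C)C[C@H](O[Si](C)(C)C(C)(C)C)CC1(C)C
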